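## Retrosynthetic overview

1. Target 41 ⇐ 6-methoxychromane 39 by oxidative opening of the pyran ring and reduction of the resulting quinone; the C13–O bond of the tertiary alcohol is therefore the phenol oxygen of a cyclization precursor.
2. 39 ⇐ seco-phenol 38 by a phenol-terminated cation–olefin cyclization that forms C8–C14 and C13–O.
3. 38 is cut at C12–C13 into fragment 1, alkyl iodide 25 (rings A/B plus lactone, 19 non-hydrogen atoms), and fragment 2, aryl vinyl iodide 35 (17 non-hydrogen atoms); they are joined by a late Negishi coupling (step 20 of 23).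
4. 25 ⇐ lactonization, C3 deoxygenation and C4 methylation of bicyclic β-keto ester 19, made by an auxiliary-controlled oxidative radical bicyclization of acyclic β-keto ester 18. 18 comes from pent-3-yn-1-ol, acrolein acetal, 2-bromoallyl alcohol, trimethyl orthoacetate and acetyl chloride; 35 comes from hydroquinone, formaldehyde and a propynyl Grignard reagent.
5. Ring order: rings A and B together (step 9), lactone ring (step 12), ring C together with a temporary pyran ring (step 22), pyran ring opened (step 23).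

Conventions: locants C1–C20 are the labdane-type locants of the diterpenoid part (C17 on C8, C16 on C13, C18 = α-methyl on C4, C19 = carbonyl on C4, C20 = OCH2 on C10, C15 = benzylic CH2). α is the face of H-5, β the face of C20. TBDPS = tert-butyldiphenylsilyl, MOM = methoxymethyl. The choice of the (1S,2R,5S) auxiliary for the 5α-H/10β series in step 9 (the fallback uses its enantiomer) and the acid-mediated ring C closure rest on recalled precedent for closely related systems, not on a checked source.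

## Route

**Fragment 1 (steps 1–13)**

Step 1
Reactants: 1 pent-3-yn-1-ol
Product: 2 tert-butyl(pent-3-yn-1-yloxy)diphenylsilane
Conditions: TBDPSCl, imidazole, DMF, rt
Reagents that add atoms: tert-butyl(chloro)diphenylsilane, CC(C)(C)[Si](Cl)(c1ccccc1)c1ccccc1
Why: Standard silylation of a primary alcohol, giving an ether that survives every step up to the fluoride treatment in step 12.

Step 2
Reactants: 2 tert-butyl(pent-3-yn-1-yloxy)diphenylsilane
Product: 4 tert-butyl{[(3E)-4-iodopent-3-en-1-yl]oxy}diphenylsilane, via alkenylzirconocene chloride 3 (not isolated)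
Conditions: Cp2Zr(H)Cl (2 equiv), THF, 50 °C; then I2, 0 °C
Reagents that add atoms: iodine, II
Why: Schwartz hydrozirconation is a syn addition that, under equilibrating conditions, places zirconium on the less hindered methyl-bearing carbon, and iodinolysis with retention gives the (E)-iodoalkene.

Step 3
Reactants: 5 3,3-dimethoxyprop-1-ene (acrolein dimethyl acetal); 4 tert-butyl{[(3E)-4-iodopent-3-en-1-yl]oxy}diphenylsilane
Product: 8 (4E)-7-[(tert-butyldiphenylsilyl)oxy]-4-methylhept-4-enal, via alkylborane 6 (not isolated), via dimethyl acetal 7 (not isolated)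
Conditions: 5, 9-BBN-H, THF, 0 °C → rt; then 4, Pd(dppf)Cl2 (5 mol %), K3PO4 (aq), DMF, 50 °C; then TsOH·H2O (cat.), acetone/H2O, rt
Reagents that add atoms: water, O
Why: Anti-Markovnikov hydroboration followed by B-alkyl Suzuki–Miyaura coupling proceeds with retention of the vinyl iodide geometry (E), and mild acetal hydrolysis frees the aldehyde without touching the TBDPS ether.

Step 4
Reactants: 9 2-bromoprop-2-en-1-ol
Product: 10 [(2-bromoprop-2-en-1-yl)oxy](tert-butyl)diphenylsilane
Conditions: TBDPSCl, imidazole, DMF, rt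
Reagents that add atoms: tert-butyl(chloro)diphenylsilane, CC(C)(C)[Si](Cl)(c1ccccc1)c1ccccc1
Why: Standard silylation; the bulky silyl group later becomes the protected C20 oxygen.

Step 5
Reactants: 8 (4E)-7-[(tert-butyldiphenylsilyl)oxy]-4-methylhept-4-enal; 10 [(2-bromoprop-2-en-1-yl)oxy](tert-butyl)diphenylsilane
Product: 11 (6E)-9-[(tert-butyldiphenylsilyl)oxy]-2-{[(tert-butyldiphenylsilyl)oxy]methyl}-6-methylnona-1,6-dien-3-ol (racemic at C3)
Conditions: CrCl2 (4 equiv), NiCl2 (2 mol %), DMF, rt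
Reagents that add atoms: none
Why: Nozaki–Hiyama–Kishi addition of the alkenylchromium species is chemoselective for the aldehyde and avoids a 2-lithioallyl silyl ether that could undergo silyl migration; the racemic carbinol centre is erased in step 6.

Step 6
Reactants: 11 (6E)-9-[(tert-butyldiphenylsilyl)oxy]-2-{[(tert-butyldiphenylsilyl)oxy]methyl}-6-methylnona-1,6-dien-3-ol; 12 1,1,1-trimethoxyethane (trimethyl orthoacetate)
Product: 14 methyl (4Z,8E)-11-[(tert-butyldiphenylsilyl)oxy]-4-{[(tert-butyldiphenylsilyl)oxy]methyl}-8-methylundeca-4,8-dienoate, via ketene acetal 13 (not isolated)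
Conditions: 12 (excess), EtCO2H (cat.), 120 °C, MeOH distilled off
Reagents that add atoms: none
Why: Johnson orthoester Claisen rearrangement through a chair transition state with the C6 chain equatorial gives the trisubstituted alkene with the main chain trans, which is (4Z) by the CIP rules because CH2OSi outranks the chain.

Step 7
Reactants: 15 acetyl chloride
Product: 16 (1S,2R,5S)-5-methyl-2-(2-phenylpropan-2-yl)cyclohexyl acetate
Conditions: (1S,2R,5S)-8-phenylmenthol, pyridine, DMAP (cat.), CH2Cl2, 0 °C → rt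
Reagents that add atoms: (1S,2R,5S)-8-phenylmenthol (chiral auxiliary), O[C@H]1C[C@@H](C)CC[C@@H]1C(C)(C)c1ccccc1
Why: Simple acylation of the auxiliary alcohol, which brings in C4 and C19 together with the controller of absolute configuration.

Step 8
Reactants: 14 methyl (4Z,8E)-11-[(tert-butyldiphenylsilyl)oxy]-4-{[(tert-butyldiphenylsilyl)oxy]methyl}-8-methylundeca-4,8-dienoate; 16 (1S,2R,5S)-5-methyl-2-(2-phenylpropan-2-yl)cyclohexyl acetate
Product: 18 (1S,2R,5S)-8-phenylmenthyl (6Z,10E)-13-[(tert-butyldiphenylsilyl)oxy]-6-{[(tert-butyldiphenylsilyl)oxy]methyl}-10-methyl-3-oxotrideca-6,10-dienoate, via lithium enolate 17 (not isolated)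
Conditions: 16 (2.5 equiv), LiN(i-Pr)2 (2.5 equiv), THF, −78 °C; then 14, −78 → 0 °C
Reagents that add atoms: none
Why: Crossed Claisen condensation of the hindered acetate enolate with the methyl ester is driven by deprotonation of the β-keto ester product and forms no stereocentre.

Step 9
Reactants: 18 (1S,2R,5S)-8-phenylmenthyl (6Z,10E)-13-[(tert-butyldiphenylsilyl)oxy]-6-{[(tert-butyldiphenylsilyl)oxy]methyl}-10-methyl-3-oxotrideca-6,10-dienoate
Product: 19 (1S,2R,5S)-8-phenylmenthyl ester of the trans-decalin β-keto acid: 3-oxo; C4-H with the ester equatorial (enolisable centre); 5α-H; 10β-CH2OTBDPS; 8(17)-exo-methylene; 9β-CH2CH2OTBDPS (9α-H)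
Conditions: Mn(OAc)3·2H2O (2.2 equiv), Cu(OAc)2·H2O (1 equiv), Yb(OTf)3 (1 equiv), CF3CH2OH, −5 → 0 °C
Reagents that add atoms: none
Why: Snider-type oxidative radical polyene cyclization by trivalent manganese: the chelated α-keto ester radical closes 6-endo/6-endo through a chair–chair transition state (trans fusion, equatorial C9 chain), the cumyl phenyl ring of the auxiliary shields one face of the enol radical so that the 5α-H/10β series forms, and divalent copper oxidises the tertiary C8 radical to the exocyclic alkene.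

Step 10
Reactants: 19 bicyclic β-keto ester
Product: 20 (1S,2R,5S)-8-phenylmenthyl 12,20-bis[(tert-butyldiphenylsilyl)oxy]-3-oxo-13,14,15,16-tetranorlabd-8(17)-en-19-oate (4α-methyl; 4β-ester)
Conditions: MeI, K2CO3, acetone, rt
Reagents that add atoms: iodomethane, CI
Why: C-alkylation of the β-keto ester enolate from the α face, anti to the axial C10 CH2OTBDPS group, puts the methyl equatorial (4α) and the ester axial (4β).

Step 11
Reactants: 20 (1S,2R,5S)-8-phenylmenthyl 12,20-bis[(tert-butyldiphenylsilyl)oxy]-3-oxo-13,14,15,16-tetranorlabd-8(17)-en-19-oate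
Product: 22 (1S,2R,5S)-8-phenylmenthyl 12,20-bis[(tert-butyldiphenylsilyl)oxy]-13,14,15,16-tetranorlabd-8(17)-en-19-oate, via tosylhydrazone 21 (not isolated)
Conditions: TsNHNH2, PPTS (cat.), 4 Å MS, THF, 60 °C; then catecholborane, 0 °C → rt; then NaOAc·3H2O, 65 °C
Reagents that add atoms: none
Why: Kabalka reduction of the tosylhydrazone (hydride to C=N, loss of sulfinate and N2) removes the C3 ketone without touching the ester, silyl ethers or alkene, and no stereocentre is affected.

Step 12
Reactants: 22 (1S,2R,5S)-8-phenylmenthyl 12,20-bis[(tert-butyldiphenylsilyl)oxy]-13,14,15,16-tetranorlabd-8(17)-en-19-oate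
Product: 24 12-hydroxy-13,14,15,16-tetranorlabd-8(17)-en-19,20-olide, via dihydroxy ester 23 (not isolated)
Conditions: Bu4NF (3 equiv), THF, 0 → 50 °C
Reagents that add atoms: none
Why: Fluoride desilylation frees the C20 alkoxide, which sits 1,3-diaxial to the C19 ester and closes the δ-lactone by intramolecular transesterification, expelling the auxiliary.

Step 13
Reactants: 24 12-hydroxy-13,14,15,16-tetranorlabd-8(17)-en-19,20-olide
Product: 25 12-iodo-13,14,15,16-tetranorlabd-8(17)-en-19,20-olide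
Conditions: I2, PPh3, imidazole, CH2Cl2, 0 °C → rt
Reagents that add atoms: iodine, II
Why: Appel-type iodination converts the unhindered primary alcohol by SN2 and leaves the lactone and alkene alone.

**Fragment 2 (steps 14–19)**

Step 14
Reactants: 26 benzene-1,4-diol (hydroquinone)
Product: 27 4-methoxyphenol
Conditions: MeOH, H2SO4, NaNO2 (cat.), rt
Reagents that add atoms: methanol, CO
Why: Nitrite-promoted acid-catalysed mono-etherification stops after one methylation because the mono-ether is no longer activated in the same way.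

Step 15
Reactants: 27 4-methoxyphenol
Product: 28 1-methoxy-4-(methoxymethoxy)benzene
Conditions: MOMCl, i-Pr2NEt, CH2Cl2, 0 °C → rt
Reagents that add atoms: chloromethyl methyl ether, COCCl
Why: O-alkylation installs the MOM ether, which is both the protecting group and the stronger director for the next metalation.

Step 16
Reactants: 28 1-methoxy-4-(methoxymethoxy)benzene
Product: 30 [5-methoxy-2-(methoxymethoxy)phenyl]methanol, via aryllithium 29 (not isolated)
Conditions: n-BuLi, TMEDA, Et2O, 0 °C; then (CH2O)n, 0 °C → rt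
Reagents that add atoms: formaldehyde (as paraformaldehyde), C=O
Why: Directed ortho-metalation occurs next to the chelating MOM ether, and the aryllithium adds to formaldehyde.

Step 17
Reactants: 30 [5-methoxy-2-(methoxymethoxy)phenyl]methanol
Product: 31 2-(bromomethyl)-4-methoxy-1-(methoxymethoxy)benzene
Conditions: CBr4, PPh3, CH2Cl2, 0 °C (used at once)
Reagents that add atoms: carbon tetrabromide, BrC(Br)(Br)Br
Why: Appel bromination under neutral conditions gives the reactive electron-rich benzylic bromide without cleaving the MOM ether.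

Step 18
Reactants: 31 2-(bromomethyl)-4-methoxy-1-(methoxymethoxy)benzene; 32 prop-1-yn-1-ylmagnesium bromide (CH3C≡CMgBr)
Product: 33 2-(but-2-yn-1-yl)-4-methoxy-1-(methoxymethoxy)benzene
Conditions: CuI (10 mol %), THF, 0 → 40 °C
Reagents that add atoms: none
Why: Copper-catalysed coupling of an alkynyl Grignard reagent with a benzylic bromide gives the propargyl arene directly and avoids the allene problem of aryl-metal plus propargyl halide.

Step 19
Reactants: 33 2-(but-2-yn-1-yl)-4-methoxy-1-(methoxymethoxy)benzene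
Product: 35 2-[(2E)-3-iodobut-2-en-1-yl]-4-methoxy-1-(methoxymethoxy)benzene, via alkenylzirconocene chloride 34 (not isolated)
Conditions: Cp2Zr(H)Cl (2 equiv), THF, 50 °C; then I2, 0 °C
Reagents that add atoms: iodine, II
Why: Schwartz hydrozirconation (syn, zirconium on the methyl-bearing carbon after equilibration) and iodinolysis with retention set the (E)-trisubstituted vinyl iodide that becomes C13=C14.

**Coupling and endgame (steps 20–23)**

Step 20
Reactants: 25 12-iodo-13,14,15,16-tetranorlabd-8(17)-en-19,20-olide; 35 2-[(2E)-3-iodobut-2-en-1-yl]-4-methoxy-1-(methoxymethoxy)benzene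
Product: 37 15-[5-methoxy-2-(methoxymethoxy)phenyl]labda-8(17),13E-dien-19,20-olide, via alkylzinc iodide 36 (not isolated)
Conditions: 25, Zn dust, LiCl, THF, 40 °C; then 35, Pd(dppf)Cl2 (5 mol %), THF/NMP, 40 °C
Reagents that add atoms: none
Why: Negishi sp3–sp2 coupling: zinc insertion tolerates the lactone, and coupling at zerovalent palladium proceeds with retention of the (E)-alkene geometry, joining the two halves at C12–C13.

Step 21
Reactants: 37 15-[5-methoxy-2-(methoxymethoxy)phenyl]labda-8(17),13E-dien-19,20-olide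
Product: 38 15-(2-hydroxy-5-methoxyphenyl)labda-8(17),13E-dien-19,20-olide
Conditions: ZnBr2, n-PrSH, CH2Cl2, 0 °C, 10 min
Reagents that add atoms: none
Why: Lewis-acid/thiol cleavage of the aryl MOM ether (acetal exchange onto sulfur) is fast and nearly neutral, so the phenol is released without protonating either alkene.

Step 22
Reactants: 38 15-(2-hydroxy-5-methoxyphenyl)labda-8(17),13E-dien-19,20-olide
Product: 39 pentacyclic 6-methoxychromane lactone (8β-methyl; 9α-H; 14α-H; 13β-methyl; 13α-O-aryl; trans-fused chromane; 19,20-olide)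
Conditions: SnCl4 (1.5 equiv), CH2Cl2, −78 → −30 °C
Reagents that add atoms: none
Why: Biomimetic cation–olefin cyclization: protonation of the 8(17)-alkene gives the C8 cation, the (E)-13,14-alkene attacks it from the α face through a chair (C8 methyl β-axial, 14-H α), and the phenol oxygen captures C13 anti (13α-O, 13β-methyl).

Step 23
Reactants: 39 pentacyclic 6-methoxychromane lactone
Product: 41 strongylophorine-8, via quinone 40 (not isolated)
Conditions: (NH4)2Ce(NO3)6 (2.5 equiv), MeCN/H2O, 0 °C; then Na2S2O4 (aq), EtOAc, rt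
Reagents that add atoms: water, O
Why: Oxidative dealkylation of the hydroquinone diether by tetravalent cerium: water adds at the aryl carbons, methanol is lost and the C13–O bond stays intact as the tertiary alcohol with its configuration retained, and dithionite reduces the para-quinone to the hydroquinone.

## Compound list

1 | pent-3-yn-1-ol | CC#CCCO | starting material
2 | tert-butyl(pent-3-yn-1-yloxy)diphenylsilane | CC#CCCO[Si](c1ccccc1)(c1ccccc1)C(C)(C)C | intermediate
3 | chlorobis(cyclopentadienyl)[(2E)-5-(TBDPS-oxy)pent-2-en-2-yl]zirconium | C/C(=C\CCO[Si](c1ccccc1)(c1ccccc1)C(C)(C)C)[Zr](Cl)(C1C=CC=C1)C1C=CC=C1 | intermediate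
4 | tert-butyl{[(3E)-4-iodopent-3-en-1-yl]oxy}diphenylsilane | C/C(I)=C\CCO[Si](c1ccccc1)(c1ccccc1)C(C)(C)C | intermediate
5 | 3,3-dimethoxyprop-1-ene | C=CC(OC)OC | starting material
6 | 9-(3,3-dimethoxypropyl)-9-borabicyclo[3.3.1]nonane | COC(OC)CCB1C2CCCC1CCC2 | intermediate
7 | tert-butyl{[(3E)-7,7-dimethoxy-4-methylhept-3-en-1-yl]oxy}diphenylsilane | COC(OC)CC/C(C)=C/CCO[Si](c1ccccc1)(c1ccccc1)C(C)(C)C | intermediate
8 | (4E)-7-[(tert-butyldiphenylsilyl)oxy]-4-methylhept-4-enal | O=CCC/C(C)=C/CCO[Si](c1ccccc1)(c1ccccc1)C(C)(C)C | intermediate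
9 | 2-bromoprop-2-en-1-ol | C=C(Br)CO | starting material
10 | [(2-bromoprop-2-en-1-yl)oxy](tert-butyl)diphenylsilane | C=C(Br)CO[Si](c1ccccc1)(c1ccccc1)C(C)(C)C | intermediate
11 | (6E)-9-[(tert-butyldiphenylsilyl)oxy]-2-{[(tert-butyldiphenylsilyl)oxy]methyl}-6-methylnona-1,6-dien-3-ol (racemic) | C=C(CO[Si](c1ccccc1)(c1ccccc1)C(C)(C)C)C(O)CC/C(C)=C/CCO[Si](c1ccccc1)(c1ccccc1)C(C)(C)C | intermediate
12 | 1,1,1-trimethoxyethane | CC(OC)(OC)OC | starting material
13 | 1-methoxyvinyl ether of 11 (ketene acetal) | C=C(OC)OC(CC/C(C)=C/CCO[Si](c1ccccc1)(c1ccccc1)C(C)(C)C)C(=C)CO[Si](c1ccccc1)(c1ccccc1)C(C)(C)C | intermediate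
14 | methyl (4Z,8E)-11-[(tert-butyldiphenylsilyl)oxy]-4-{[(tert-butyldiphenylsilyl)oxy]methyl}-8-methylundeca-4,8-dienoate | COC(=O)CC/C(CO[Si](c1ccccc1)(c1ccccc1)C(C)(C)C)=C/CC/C(C)=C/CCO[Si](c1ccccc1)(c1ccccc1)C(C)(C)C | intermediate
15 | acetyl chloride | CC(=O)Cl | starting material
16 | (1S,2R,5S)-5-methyl-2-(2-phenylpropan-2-yl)cyclohexyl acetate | CC(=O)O[C@H]1C[C@@H](C)CC[C@@H]1C(C)(C)c1ccccc1 | intermediate
17 | lithium enolate of 16 | C=C(O[Li])O[C@H]1C[C@@H](C)CC[C@@H]1C(C)(C)c1ccccc1 | intermediate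
18 | (1S,2R,5S)-8-phenylmenthyl (6Z,10E)-13-[(tert-butyldiphenylsilyl)oxy]-6-{[(tert-butyldiphenylsilyl)oxy]methyl}-10-methyl-3-oxotrideca-6,10-dienoate | O=C(CC(=O)CC/C(CO[Si](c1ccccc1)(c1ccccc1)C(C)(C)C)=C/CC/C(C)=C/CCO[Si](c1ccccc1)(c1ccccc1)C(C)(C)C)O[C@H]1C[C@@H](C)CC[C@@H]1C(C)(C)c1ccccc1 | intermediate
19 | bicyclic β-keto ester (3-oxo; 4-H, ester equatorial; 5α-H; 10β-CH2OTBDPS; 8(17)-ene; 9β-CH2CH2OTBDPS) | C=C1CC[C@@H]2[C@](CO[Si](c3ccccc3)(c3ccccc3)C(C)(C)C)(CCC(=O)[C@H]2C(=O)O[C@H]2C[C@@H](C)CC[C@@H]2C(C)(C)c2ccccc2)[C@H]1CCO[Si](c1ccccc1)(c1ccccc1)C(C)(C)C | intermediate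
20 | (1S,2R,5S)-8-phenylmenthyl 12,20-bis[(tert-butyldiphenylsilyl)oxy]-3-oxo-13,14,15,16-tetranorlabd-8(17)-en-19-oate | C=C1CC[C@@H]2[C@](CO[Si](c3ccccc3)(c3ccccc3)C(C)(C)C)(CCC(=O)[C@]2(C)C(=O)O[C@H]2C[C@@H](C)CC[C@@H]2C(C)(C)c2ccccc2)[C@H]1CCO[Si](c1ccccc1)(c1ccccc1)C(C)(C)C | intermediate
21 | 3-(4-methylbenzenesulfonyl)hydrazone of 20 | C=C1CC[C@@H]2[C@](CO[Si](c3ccccc3)(c3ccccc3)C(C)(C)C)(CCC(=NNS(=O)(=O)c3ccc(C)cc3)[C@]2(C)C(=O)O[C@H]2C[C@@H](C)CC[C@@H]2C(C)(C)c2ccccc2)[C@H]1CCO[Si](c1ccccc1)(c1ccccc1)C(C)(C)C | intermediate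
22 | (1S,2R,5S)-8-phenylmenthyl 12,20-bis[(tert-butyldiphenylsilyl)oxy]-13,14,15,16-tetranorlabd-8(17)-en-19-oate | C=C1CC[C@@H]2[C@](CO[Si](c3ccccc3)(c3ccccc3)C(C)(C)C)(CCC[C@]2(C)C(=O)O[C@H]2C[C@@H](C)CC[C@@H]2C(C)(C)c2ccccc2)[C@H]1CCO[Si](c1ccccc1)(c1ccccc1)C(C)(C)C | intermediate
23 | (1S,2R,5S)-8-phenylmenthyl 12,20-dihydroxy-13,14,15,16-tetranorlabd-8(17)-en-19-oate | C=C1CC[C@@H]2[C@](CO)(CCC[C@]2(C)C(=O)O[C@H]2C[C@@H](C)CC[C@@H]2C(C)(C)c2ccccc2)[C@H]1CCO | intermediate
24 | 12-hydroxy-13,14,15,16-tetranorlabd-8(17)-en-19,20-olide | C=C1CC[C@@H]2[C@]3(CCC[C@]2(C)C(=O)OC3)[C@H]1CCO | intermediate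
25 | 12-iodo-13,14,15,16-tetranorlabd-8(17)-en-19,20-olide | C=C1CC[C@@H]2[C@]3(CCC[C@]2(C)C(=O)OC3)[C@H]1CCI | intermediate
26 | benzene-1,4-diol | Oc1ccc(O)cc1 | starting material
27 | 4-methoxyphenol | COc1ccc(O)cc1 | intermediate
28 | 1-methoxy-4-(methoxymethoxy)benzene | COCOc1ccc(OC)cc1 | intermediate
29 | [5-methoxy-2-(methoxymethoxy)phenyl]lithium | COCOc1ccc(OC)cc1[Li] | intermediate
30 | [5-methoxy-2-(methoxymethoxy)phenyl]methanol | COCOc1ccc(OC)cc1CO | intermediate
31 | 2-(bromomethyl)-4-methoxy-1-(methoxymethoxy)benzene | COCOc1ccc(OC)cc1CBr | intermediate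
32 | prop-1-yn-1-ylmagnesium bromide | CC#C[Mg]Br | starting material
33 | 2-(but-2-yn-1-yl)-4-methoxy-1-(methoxymethoxy)benzene | CC#CCc1cc(OC)ccc1OCOC | intermediate
34 | chlorobis(cyclopentadienyl){(2E)-4-[5-methoxy-2-(methoxymethoxy)phenyl]but-2-en-2-yl}zirconium | C/C(=C\Cc1cc(OC)ccc1OCOC)[Zr](Cl)(C1C=CC=C1)C1C=CC=C1 | intermediate
35 | 2-[(2E)-3-iodobut-2-en-1-yl]-4-methoxy-1-(methoxymethoxy)benzene | C/C(I)=C\Cc1cc(OC)ccc1OCOC | intermediate
36 | (19,20-olide-13,14,15,16-tetranorlabd-8(17)-en-12-yl)zinc iodide | C=C1CC[C@@H]2[C@]3(CCC[C@]2(C)C(=O)OC3)[C@H]1CC[Zn]I | intermediate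
37 | 15-[5-methoxy-2-(methoxymethoxy)phenyl]labda-8(17),13E-dien-19,20-olide | C=C1CC[C@@H]2[C@]3(CCC[C@]2(C)C(=O)OC3)[C@H]1CC/C(C)=C/Cc1cc(OC)ccc1OCOC | intermediate
38 | 15-(2-hydroxy-5-methoxyphenyl)labda-8(17),13E-dien-19,20-olide | C=C1CC[C@@H]2[C@]3(CCC[C@]2(C)C(=O)OC3)[C@H]1CC/C(C)=C/Cc1cc(OC)ccc1O | intermediate
39 | pentacyclic 6-methoxychromane lactone (O-methyl ether of the ring-closed chromanol) | C[C@@]12CC[C@@H]3[C@]4(CCC[C@]3(C)C(=O)OC4)[C@H]1CC[C@]1(C)Oc3ccc(OC)cc3C[C@H]12 | intermediate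
40 | quinone of the target (2-substituted 1,4-benzoquinone with 13α-OH) | C[C@@]12CC[C@@H]3[C@]4(CCC[C@]3(C)C(=O)OC4)[C@H]1CC[C@](C)(O)[C@H]2CC1=CC(=O)C=CC1=O | intermediate
41 | strongylophorine-8 | C[C@@]12CC[C@@H]3[C@]4(CCC[C@]3(C)C(=O)OC4)[C@H]1CC[C@](C)(O)[C@H]2Cc1cc(O)ccc1O | target

## Step count and risks

Total step count: 23.
Longest linear sequence: 15 steps (1, 2, 3, 5, 6, 8, 9, 10, 11, 12, 13, 20, 21, 22, 23).

Steps most likely to fail:

Step 9 (radical bicyclization). The cyclic β-keto ester 19 still has an acidic C4–H and can be oxidised further by trivalent manganese; the facial control by the auxiliary and the exocyclic/endocyclic alkene ratio are also uncertain for this substrate. Fallback: set out from F4 (the enantiomer of 18, made from (1R,2S,5R)-8-phenylmenthol as in steps 7 and 8) and C-methylate it first (MeI, K2CO3, acetone) to the α-methyl β-keto ester F1 (both C2 epimers, the centre becomes the radical carbon). F1 is then cyclised under Mn(OAc)3·2H2O/Cu(OAc)2·H2O in AcOH at rt; for this α-methyl radical, without Yb(OTf)3, the sense of induction is expected to be the reverse of that with 18, so here the 5α-H/10β series needs the (1R,2S,5R) auxiliary. The quaternary C4 is now formed in the radical step with the ester axial, and the product cannot enolise, so over-oxidation is excluded. This gives F5 (the (1R,2S,5R)-8-phenylmenthyl analogue of 20) directly, so step 10 is skipped; F5 is taken through steps 11 and 12, and the route is rejoined at 24.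

Step 22 (ring C closure). The acid can protonate the 13,14-alkene instead of the 8(17)-alkene, so that the phenol closes a simple 2,2-dialkylchromane without forming C8–C14. Fallback: set out from 38 and convert the 1,1-disubstituted alkene selectively into the tertiary C8 chloride F2 (C8 epimers, inconsequential) by hydrogen-atom-transfer Markovnikov hydrochlorination (Co(BF4)2·6H2O with a salicylaldimine ligand as catalyst, PhSiH3, TsCl, EtOH, rt). F2 is ionised with AgOTf and 2,6-di-tert-butyl-4-methylpyridine in CH2Cl2 at −78 °C. The C8 cation is then generated by halide abstraction with no Brønsted acid present, so only the desired cyclization and phenol capture can follow, and the route is rejoined at 39.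

Step 23 (oxidative opening of the chromane). Tetravalent cerium on the diether could give ortho-quinone or over-oxidation products instead of clean para-quinone formation. Fallback: set out from 39 and cleave only the aryl methyl ether (BCl3, n-Bu4NI, CH2Cl2, −78 → 0 °C) to the free chromanol F3. Its phenol is oxidised with PhI(OAc)2 in MeCN/H2O at 0 °C; the phenoxonium ion is captured by water at the carbon bearing the ring oxygen and the hemiketal opens to quinone 40, where the route is rejoined before the dithionite reduction to 41.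

## Further compounds

F1 | step 9 | (1R,2S,5R)-8-phenylmenthyl (6Z,10E)-13-[(tert-butyldiphenylsilyl)oxy]-6-{[(tert-butyldiphenylsilyl)oxy]methyl}-2,10-dimethyl-3-oxotrideca-6,10-dienoate (C2 epimers) | CC(C(=O)CC/C(CO[Si](c1ccccc1)(c1ccccc1)C(C)(C)C)=C/CC/C(C)=C/CCO[Si](c1ccccc1)(c1ccccc1)C(C)(C)C)C(=O)O[C@@H]1C[C@H](C)CC[C@H]1C(C)(C)c1ccccc1
F2 | step 22 | 8-chloro-15-(2-hydroxy-5-methoxyphenyl)labd-13E-en-19,20-olide (C8 epimers) | CC1(Cl)CC[C@@H]2[C@]3(CCC[C@]2(C)C(=O)OC3)[C@H]1CC/C(C)=C/Cc1cc(OC)ccc1O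
F3 | step 23 | pentacyclic 6-hydroxychromane lactone (O-demethyl 39) | C[C@@]12CC[C@@H]3[C@]4(CCC[C@]3(C)C(=O)OC4)[C@H]1CC[C@]1(C)Oc3ccc(O)cc3C[C@H]12
F4 | step 9 | (1R,2S,5R)-8-phenylmenthyl (6Z,10E)-13-[(tert-butyldiphenylsilyl)oxy]-6-{[(tert-butyldiphenylsilyl)oxy]methyl}-10-methyl-3-oxotrideca-6,10-dienoate | O=C(CC(=O)CC/C(CO[Si](c1ccccc1)(c1ccccc1)C(C)(C)C)=C/CC/C(C)=C/CCO[Si](c1ccccc1)(c1ccccc1)C(C)(C)C)O[C@@H]1C[C@H](C)CC[C@H]1C(C)(C)c1ccccc1
F5 | step 9 | (1R,2S,5R)-8-phenylmenthyl 12,20-bis[(tert-butyldiphenylsilyl)oxy]-3-oxo-13,14,15,16-tetranorlabd-8(17)-en-19-oate | C=C1CC[C@@H]2[C@](CO[Si](c3ccccc3)(c3ccccc3)C(C)(C)C)(CCC(=O)[C@]2(C)C(=O)O[C@@H]2C[C@H](C)CC[C@H]2C(C)(C)c2ccccc2)[C@H]1CCO[Si](c1ccccc1)(c1ccccc1)C(C)(C)C
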